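**Retrosynthetic overview**
- The stilbene aryl–vinyl bond is cut last (Mizoroki–Heck of an aryl bromide with 3,5-diacetoxystyrene); the three phenols are freed at the end without acid.
- In the cyclohexene ring, the C(CH3)=CH unit comes from a ketone (kinetic enol triflate, then methyl coupling). The stereocentre comes from enantioselective protonation of an enol silane. The second methyl of the CMe2 carbon comes from conjugate methylation of an achiral 2-benzyl-3-methylcyclohex-2-enone.
- Key disconnection: that enone is cut into a linear β-keto ester and methyl vinyl ketone. One operation makes the bond between the vinylic CH and its neighbouring CH2 (Michael) and the bond between the stereocentre carbon and the CMe2 carbon (aldol, first as C=C), and removes the activating ester as CO2.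
- Enabling feature: in the trimethylcyclohexene ring the methyl-bearing sp2 carbon can stand at the ketone level, so its two ring neighbours (the stereocentre carbon and the vinylic CH) are both α-carbons of one ketone. The quaternary ring carbon and the two ring CH2 groups can be the carbonyl, α- and β-carbons of methyl vinyl ketone.
- Ring order: both benzene rings are bought; the lactone ring of the starting chromanone is opened in step 1; the cyclohexene ring is the only ring built (step 3).

Key step: step 3

Remark: 6-bromo-3,4-dihydro-2H-chromen-2-one, 3,5-diacetoxystyrene and 2-hydroxy-2′-methoxy-1,1′-binaphthyl are taken as purchasable. Locants used below for the carbocycle: C1 = stereocentre, C2 = methyl-bearing sp2 carbon, C3 = vinylic CH, C4 and C5 = the two CH2, C6 = CMe2.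

**Step 1**
Reactants: 1 6-bromo-3,4-dihydro-2H-chromen-2-one; 2 tert-butyl acetate
Product: 4 tert-butyl 5-(5-bromo-2-hydroxyphenyl)-3-oxopentanoate, via lithium enolate 3 (not isolated)
Conditions: 2 (2.6 equiv), LiN(i-Pr)2 (2.6 equiv), THF, −78 °C; then 1, −78 → −30 °C; aq. NH4Cl
Reagents that add atoms: none
Why: Crossed Claisen condensation (acylation of an ester enolate by a lactone): the aryl ester carbonyl of 1 is attacked by 3, the phenoxide leaves, and the β-keto ester formed is shielded from a second addition as its enolate; no stereocentre is formed.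

**Step 2**
Reactants: 4 tert-butyl 5-(5-bromo-2-hydroxyphenyl)-3-oxopentanoate
Product: 5 tert-butyl 5-{5-bromo-2-[tri(propan-2-yl)silyloxy]phenyl}-3-oxopentanoate
Conditions: i-Pr3SiCl, imidazole, DMF, rt
Reagents that add atoms: chlorotri(propan-2-yl)silane (TIPSCl), CC(C)[Si](Cl)(C(C)C)C(C)C
Why: Silyl ether formation: the phenol should react with the bulky chlorosilane much faster than the keto ester enol, and the aryl triisopropylsilyl ether should withstand the acid, Grignard, amide-base and palladium steps that follow.

**Step 3**
Reactants: 5 tert-butyl 5-{5-bromo-2-[tri(propan-2-yl)silyloxy]phenyl}-3-oxopentanoate; 6 but-3-en-2-one (methyl vinyl ketone)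
Product: 9 2-({5-bromo-2-[tri(propan-2-yl)silyloxy]phenyl}methyl)-3-methylcyclohex-2-en-1-one, via Michael adduct 7 (not isolated), via 1,5-diketone 8 (not isolated)
Conditions: 6 (1.1 equiv), Et3N (10 mol %), toluene, rt; then TsOH·H2O (30 mol %), toluene, 80 → 110 °C, Dean–Stark
Reagents that add atoms: none
Why: Amine-catalysed Michael addition of the doubly activated C–H of 5 (future C3) to the β-carbon of 6 (future C4) makes the first bond and gives 7; the acid then cleaves the tert-butyl ester, the β-keto acid loses CO2 to give 8, and acid-catalysed intramolecular aldol condensation of the enol on the arylethyl side (future C1) with the methyl ketone carbonyl (future C6) makes the second bond as the C1=C6 double bond of the enone. The closest known reaction type is the Robinson-type Michael/aldol annulation of a β-keto ester with methyl vinyl ketone, run with acid-mediated decarboxylation in the same pot. The one ring closed is the cyclohexenone, by a 6-(enolendo)-exo-trig aldol addition followed by loss of water. No stereocentre is formed, since 9 is achiral; the C1 stereocentre is set in step 5. Two regioselectivities are needed: Michael attack through C3 and not C1, secured by the ester on C3, and aldol closure through C1 and not through the methyl group of the butanone unit, secured by the preference of acid for the more substituted enol and by the reversibility of the aldol step, which should funnel to the more stable tetrasubstituted enone (the remaining closures would give four-membered rings).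

**Step 4**
Reactants: 9 2-({5-bromo-2-[tri(propan-2-yl)silyloxy]phenyl}methyl)-3-methylcyclohex-2-en-1-one
Product: 10 {[2-({5-bromo-2-[tri(propan-2-yl)silyloxy]phenyl}methyl)-3,3-dimethylcyclohex-1-en-1-yl]oxy}trimethylsilane
Conditions: MeMgBr (1.5 equiv), CuBr·SMe2 (10 mol %), Me3SiCl (2 equiv), DMPU, THF, −78 → −40 °C; Et3N, cold aq. NaHCO3
Reagents that add atoms: methylmagnesium bromide, C[Mg]Br; chlorotrimethylsilane, C[Si](C)(C)Cl
Why: Chlorosilane-accelerated copper-catalysed conjugate addition of a Grignard reagent to the β-methyl enone should create the quaternary CMe2 carbon and trap the regio-defined tetrasubstituted enolate as its silyl ether; the product is still achiral, and the aryl bromide should be inert to MeMgBr at this temperature.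

**Step 5**
Reactants: 10 {[2-({5-bromo-2-[tri(propan-2-yl)silyloxy]phenyl}methyl)-3,3-dimethylcyclohex-1-en-1-yl]oxy}trimethylsilane
Product: 11 (2S)-2-({5-bromo-2-[tri(propan-2-yl)silyloxy]phenyl}methyl)-3,3-dimethylcyclohexan-1-one
Conditions: 2-hydroxy-2′-methoxy-1,1′-binaphthyl (1.1 equiv, enantiomer as required for 11), SnCl4 (1.0 equiv), toluene, −78 °C; aq. NaHCO3
Reagents that add atoms: none
Why: Enantioselective protonation of a silyl enol ether by a Lewis acid-assisted chiral Brønsted acid: the tin-bound binaphthol should deliver the proton to one face of the planar enol silane and so set the only stereocentre by reagent control; the sense is to be confirmed on the first run, and both ligand enantiomers are equally available.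

**Step 6**
Reactants: 11 (2S)-2-({5-bromo-2-[tri(propan-2-yl)silyloxy]phenyl}methyl)-3,3-dimethylcyclohexan-1-one
Product: 13 (6S)-6-({5-bromo-2-[tri(propan-2-yl)silyloxy]phenyl}methyl)-5,5-dimethylcyclohex-1-en-1-yl trifluoromethanesulfonate, via potassium enolate 12 (not isolated)
Conditions: KN(SiMe3)2, THF, −78 °C; then PhNTf2, −78 → 0 °C
Reagents that add atoms: N-phenylbis(trifluoromethanesulfonimide), O=S(=O)(N(c1ccccc1)S(=O)(=O)C(F)(F)F)C(F)(F)F
Why: Kinetic enolate formation and O-triflation: the amide base at −78 °C should remove a proton from the open C3 methylene and not from the C1 methine flanked by CMe2, so the stereocentre is untouched and the double bond is placed towards C3 only.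

**Step 7**
Reactants: 13 (6S)-6-({5-bromo-2-[tri(propan-2-yl)silyloxy]phenyl}methyl)-5,5-dimethylcyclohex-1-en-1-yl trifluoromethanesulfonate
Product: 14 (4-bromo-2-{[(1S)-2,6,6-trimethylcyclohex-2-en-1-yl]methyl}phenoxy)tri(propan-2-yl)silane
Conditions: MeMgBr (1.3 equiv), Fe(acac)3 (5 mol %), THF/NMP, −30 °C
Reagents that add atoms: methylmagnesium bromide, C[Mg]Br
Why: Iron-catalysed Kumada-type coupling of an alkenyl triflate with a Grignard reagent should replace the triflate by methyl without moving the double bond; alkenyl triflates couple fast at −30 °C whereas an electron-rich aryl bromide should not react with MeMgBr under these conditions, and the stereocentre is not involved.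

**Step 8**
Reactants: 14 (4-bromo-2-{[(1S)-2,6,6-trimethylcyclohex-2-en-1-yl]methyl}phenoxy)tri(propan-2-yl)silane; 15 5-ethenyl-1,3-phenylene diacetate (3,5-diacetoxystyrene)
Product: 16 5-[(E)-2-(4-[tri(propan-2-yl)silyloxy]-3-{[(1S)-2,6,6-trimethylcyclohex-2-en-1-yl]methyl}phenyl)ethenyl]-1,3-phenylene diacetate
Conditions: 15 (1.3 equiv), Pd(OAc)2 (5 mol %), P(o-tol)3 (10 mol %), Et3N, DMF, 100 °C
Reagents that add atoms: none
Why: Mizoroki–Heck reaction: oxidative addition of zerovalent palladium into the aryl bromide, insertion at the terminal carbon of the styrene and syn β-hydride elimination should give the (E)-stilbene, while the hindered trisubstituted ring alkene does not compete.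

**Step 9**
Reactants: 16 5-[(E)-2-(4-[tri(propan-2-yl)silyloxy]-3-{[(1S)-2,6,6-trimethylcyclohex-2-en-1-yl]methyl}phenyl)ethenyl]-1,3-phenylene diacetate
Product: 18 5-[(E)-2-(4-hydroxy-3-{[(1S)-2,6,6-trimethylcyclohex-2-en-1-yl]methyl}phenyl)ethenyl]benzene-1,3-diol, via diacetate phenol 17 (not isolated)
Conditions: Bu4NF, AcOH, THF, 0 °C; then K2CO3, MeOH, rt, argon, dark; aq. NH4Cl
Reagents that add atoms: none
Why: Buffered fluoride cleavage of the aryl silyl ether followed by base-catalysed methanolysis of the aryl acetates (transesterification) avoids any strong acid, which would add the freed phenol across the ring double bond; no stereocentre is affected.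

**Compound list**
1 | 6-bromo-3,4-dihydro-2H-chromen-2-one | O=C1CCc2cc(Br)ccc2O1 | starting material
2 | tert-butyl acetate | CC(=O)OC(C)(C)C | starting material
3 | lithium 1-tert-butoxyethen-1-olate (lithium enolate of 2) | [Li+].[O-]C(=C)OC(C)(C)C | intermediate
4 | tert-butyl 5-(5-bromo-2-hydroxyphenyl)-3-oxopentanoate | CC(C)(C)OC(=O)CC(=O)CCc1cc(Br)ccc1O | intermediate
5 | tert-butyl 5-{5-bromo-2-[tri(propan-2-yl)silyloxy]phenyl}-3-oxopentanoate | CC(C)(C)OC(=O)CC(=O)CCc1cc(Br)ccc1O[Si](C(C)C)(C(C)C)C(C)C | intermediate
6 | but-3-en-2-one | CC(=O)C=C | starting material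
7 | tert-butyl 2-(3-{5-bromo-2-[tri(propan-2-yl)silyloxy]phenyl}propanoyl)-5-oxohexanoate (racemic) | CC(=O)CCC(C(=O)OC(C)(C)C)C(=O)CCc1cc(Br)ccc1O[Si](C(C)C)(C(C)C)C(C)C | intermediate
8 | 1-{5-bromo-2-[tri(propan-2-yl)silyloxy]phenyl}octane-3,7-dione | CC(=O)CCCC(=O)CCc1cc(Br)ccc1O[Si](C(C)C)(C(C)C)C(C)C | intermediate
9 | 2-({5-bromo-2-[tri(propan-2-yl)silyloxy]phenyl}methyl)-3-methylcyclohex-2-en-1-one | CC1=C(Cc2cc(Br)ccc2O[Si](C(C)C)(C(C)C)C(C)C)C(=O)CCC1 | intermediate
10 | {[2-({5-bromo-2-[tri(propan-2-yl)silyloxy]phenyl}methyl)-3,3-dimethylcyclohex-1-en-1-yl]oxy}trimethylsilane | C[Si](C)(C)OC1=C(Cc2cc(Br)ccc2O[Si](C(C)C)(C(C)C)C(C)C)C(C)(C)CCC1 | intermediate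
11 | (2S)-2-({5-bromo-2-[tri(propan-2-yl)silyloxy]phenyl}methyl)-3,3-dimethylcyclohexan-1-one | O=C1CCCC(C)(C)[C@@H]1Cc1cc(Br)ccc1O[Si](C(C)C)(C(C)C)C(C)C | intermediate
12 | potassium (6S)-6-({5-bromo-2-[tri(propan-2-yl)silyloxy]phenyl}methyl)-5,5-dimethylcyclohex-1-en-1-olate | [K+].[O-]C1=CCCC(C)(C)[C@@H]1Cc1cc(Br)ccc1O[Si](C(C)C)(C(C)C)C(C)C | intermediate
13 | (6S)-6-({5-bromo-2-[tri(propan-2-yl)silyloxy]phenyl}methyl)-5,5-dimethylcyclohex-1-en-1-yl trifluoromethanesulfonate | O=S(=O)(OC1=CCCC(C)(C)[C@@H]1Cc1cc(Br)ccc1O[Si](C(C)C)(C(C)C)C(C)C)C(F)(F)F | intermediate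
14 | (4-bromo-2-{[(1S)-2,6,6-trimethylcyclohex-2-en-1-yl]methyl}phenoxy)tri(propan-2-yl)silane | CC1=CCCC(C)(C)[C@@H]1Cc1cc(Br)ccc1O[Si](C(C)C)(C(C)C)C(C)C | intermediate
15 | 5-ethenyl-1,3-phenylene diacetate | C=Cc1cc(OC(C)=O)cc(OC(C)=O)c1 | starting material
16 | 5-[(E)-2-(4-[tri(propan-2-yl)silyloxy]-3-{[(1S)-2,6,6-trimethylcyclohex-2-en-1-yl]methyl}phenyl)ethenyl]-1,3-phenylene diacetate | CC1=CCCC(C)(C)[C@@H]1Cc1cc(/C=C/c2cc(OC(C)=O)cc(OC(C)=O)c2)ccc1O[Si](C(C)C)(C(C)C)C(C)C | intermediate
17 | 5-[(E)-2-(4-hydroxy-3-{[(1S)-2,6,6-trimethylcyclohex-2-en-1-yl]methyl}phenyl)ethenyl]-1,3-phenylene diacetate | CC1=CCCC(C)(C)[C@@H]1Cc1cc(/C=C/c2cc(OC(C)=O)cc(OC(C)=O)c2)ccc1O | intermediate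
18 | 5-[(E)-2-(4-hydroxy-3-{[(1S)-2,6,6-trimethylcyclohex-2-en-1-yl]methyl}phenyl)ethenyl]benzene-1,3-diol | CC1=CCCC(C)(C)[C@@H]1Cc1cc(/C=C/c2cc(O)cc(O)c2)ccc1O | target

**Step count and risks**
Total step count: 9. Longest linear sequence: 9 steps (1 → 18).

Steps most likely to fail, each with a fallback:

Step 5. The proton transfer may show poor facial selectivity, because the protonated carbon carries an alkyl and not an aryl group, and adventitious acid may hydrolyse the enol silane without control. The fallback sets out from 10 and comes back at 11, and sets the stereocentre by dynamic kinetic resolution instead. Compound 10 is hydrolysed with K2CO3 in MeOH to racemic 2-({5-bromo-2-[tri(propan-2-yl)silyloxy]phenyl}methyl)-3,3-dimethylcyclohexan-1-one F1. F1 is hydrogenated under Noyori conditions (H2, RuCl2[(S)-binap][(S,S)-dpen] or its mirror image as assigned in a first run, t-BuOK, i-PrOH); the C1–H should epimerise through the enolate while one enantiomer is reduced faster, to give (1R,2S)-2-({5-bromo-2-[tri(propan-2-yl)silyloxy]phenyl}methyl)-3,3-dimethylcyclohexan-1-ol F2. Dess–Martin oxidation of F2 under buffered, non-epimerising conditions then gives 11.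

Step 3. The aldol closure may go through the wrong enol (the methyl group of the butanone unit) and give the regioisomeric enone; a second Michael addition or loss of the silyl ether in hot acid may also occur. The fallback sets out from 5 and 6 and comes back at 9. The annulation is run stepwise and closed under base with the ester still in place, so that a different element decides the regiochemistry. Adduct 7 is isolated after the amine-catalysed Michael addition and treated with t-BuOK in t-BuOH. Only closure through C1 leaves an enolisable β-keto ester, the thermodynamic sink, and should give tert-butyl 3-({5-bromo-2-[tri(propan-2-yl)silyloxy]phenyl}methyl)-4-methyl-2-oxocyclohex-3-ene-1-carboxylate F3. TsOH in toluene at 80 °C then removes the tert-butyl group and CO2 from F3 and gives 9.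

Step 7. Coupling at the hindered alkenyl triflate may be slow, with competing reduction of the triflate or reaction at the aryl bromide. The fallback sets out from 11 and comes back at 14. The methyl carbon is brought in as a methylidene on the ketone and the double bond is then moved into the ring. Non-basic Takai–Lombardo methylenation of 11 (Zn, CH2Br2, TiCl4, THF/CH2Cl2), which should not epimerise C1, gives (4-bromo-2-{[(1S)-2,2-dimethyl-6-methylidenecyclohexyl]methyl}phenoxy)tri(propan-2-yl)silane F4. RhCl3·3H2O (cat.) in EtOH at 70 °C should then isomerise the exocyclic alkene of F4 to the trisubstituted ring alkene through the less hindered C3–H, giving 14.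

Further compounds
F1 | step 5 | 2-({5-bromo-2-[tri(propan-2-yl)silyloxy]phenyl}methyl)-3,3-dimethylcyclohexan-1-one (racemic) | O=C1CCCC(C)(C)C1Cc1cc(Br)ccc1O[Si](C(C)C)(C(C)C)C(C)C
F2 | step 5 | (1R,2S)-2-({5-bromo-2-[tri(propan-2-yl)silyloxy]phenyl}methyl)-3,3-dimethylcyclohexan-1-ol | O[C@@H]1CCCC(C)(C)[C@@H]1Cc1cc(Br)ccc1O[Si](C(C)C)(C(C)C)C(C)C
F3 | step 3 | tert-butyl 3-({5-bromo-2-[tri(propan-2-yl)silyloxy]phenyl}methyl)-4-methyl-2-oxocyclohex-3-ene-1-carboxylate (racemic) | CC1=C(Cc2cc(Br)ccc2O[Si](C(C)C)(C(C)C)C(C)C)C(=O)C(C(=O)OC(C)(C)C)CC1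
F4 | step 7 | (4-bromo-2-{[(1S)-2,2-dimethyl-6-methylidenecyclohexyl]methyl}phenoxy)tri(propan-2-yl)silane | C=C1CCCC(C)(C)[C@@H]1Cc1cc(Br)ccc1O[Si](C(C)C)(C(C)C)C(C)C
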